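The plan rests on cutting the C5–C6 bond of the cyclohexane ring (ring atoms C1 CMe2, C2 CHBr, C3 CH2, C4 CHCl, C5, C6 CHCl; side chain C7, C8). The E-configured exocyclic C5=C7 alkene flanked by heteroatom-bearing C6 is read as the product of a syn reductive coupling between a C5≡C7 alkyne and a C6 aldehyde. One nickel-catalysed operation closes the six-membered ring, forms C5–C6, sets the C6 carbinol and fixes the alkene geometry. Its precursor is an acyclic 2,2-dimethyloct-6-ynal that already carries the C2 bromide, a C4 silyl ether and a C8 PMB ether; the two chlorides and the allylic bromide follow by substitution.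

Key step: step 8

Remark: ring compounds and all Why lines use the target locants C1–C8, acyclic compounds are named with their own chain locants; the isopinocampheylboranes are identified by the α-pinene enantiomer they derive from (l from (−)-, d from (+)-α-pinene); E/Z letters of some intermediates change with CIP ranking although the geometry (C8 cis to C4) is the same throughout.

Step 1
Reactants: 1 4-methoxybenzyl propargyl ether
Product: 4 4-(4-methoxybenzyloxy)but-2-ynal, via lithium acetylide 2 (not isolated), via lithium hemiaminal alkoxide 3 (not isolated)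
Conditions: n-BuLi, THF, −78 °C; DMF, −78 to 0 °C; inverse quench into aq. KH2PO4
Reagents that add atoms: N,N-dimethylformamide, CN(C)C=O
Why: Deprotonation of the terminal alkyne and formylation of the lithium acetylide with DMF (Bouveault-type formylation) should give the ynal, the buffered inverse quench collapsing the hemiaminal before the liberated amine can add in conjugate fashion.

Step 2
Reactants: 4 4-(4-methoxybenzyloxy)but-2-ynal
Product: 6 (4R)-7-(4-methoxybenzyloxy)hept-1-en-5-yn-4-ol, via borinate ester 5 (not isolated)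
Conditions: lIpc2B(allyl), Et2O, −78 °C; NaOH, H2O2, 0 °C
Reagents that add atoms: B-allylbis(isopinocampheyl)borane of the (−)-α-pinene series, C=CCB([C@@H]1[C@@H](C)[C@@H]2C[C@H](C1)C2(C)C)[C@@H]1[C@@H](C)[C@@H]2C[C@H](C1)C2(C)C
Why: Brown asymmetric allylboration through a chair-like six-membered transition state, in which the l-isopinocampheyl reagent should deliver allyl to the Re face of the ynal and so set C4 as R, the peroxide work-up cleaving the borinate.

Step 3
Reactants: 6 (4R)-7-(4-methoxybenzyloxy)hept-1-en-5-yn-4-ol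
Product: 7 (4R)-4-(tert-butyldimethylsilyloxy)-7-(4-methoxybenzyloxy)hept-1-en-5-yne
Conditions: TBSCl, imidazole, DMF, 23 °C
Reagents that add atoms: tert-butyldimethylsilyl chloride, CC(C)(C)[Si](C)(C)Cl
Why: Imidazole-promoted silylation of an unhindered secondary propargylic alcohol is routine and touches no stereocentre.

Step 4
Reactants: 7 (4R)-4-(tert-butyldimethylsilyloxy)-7-(4-methoxybenzyloxy)hept-1-en-5-yne
Product: 9 (3R)-3-(tert-butyldimethylsilyloxy)-6-(4-methoxybenzyloxy)hex-4-ynal, via vicinal diol 8 (not isolated)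
Conditions: OsO4 (2 mol%), NaIO4, 2,6-lutidine, dioxane/H2O, 23 °C
Reagents that add atoms: osmium tetroxide, O=[Os](=O)(=O)=O (delivers the aldehyde oxygen; re-oxidised by sodium periodate, [Na+].[O-][I](=O)(=O)=O)
Why: Lemieux–Johnson oxidation, in which OsO4 dihydroxylates the terminal alkene far faster than the internal alkyne or the anisyl ring and periodate cleaves the diol in the same flask, the lutidine buffer protecting the β-silyloxy aldehyde, which is used crude.

Step 5
Reactants: 9 (3R)-3-(tert-butyldimethylsilyloxy)-6-(4-methoxybenzyloxy)hex-4-ynal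
Product: 11 (4R,6R)-6-(tert-butyldimethylsilyloxy)-9-(4-methoxybenzyloxy)-3,3-dimethylnon-1-en-7-yn-4-ol, via borinate ester 10 (not isolated)
Conditions: dIpc2B(prenyl) [from Ipc2BH of the (+)-α-pinene series and 3-methylbuta-1,2-diene, THF, −25 °C], Et2O, −78 °C; NaOH, H2O2, 0 °C
Reagents that add atoms: B-prenylbis(isopinocampheyl)borane of the (+)-α-pinene series, CC(C)=CCB([C@H]1[C@H](C)[C@H]2C[C@@H](C1)C2(C)C)[C@H]1[C@H](C)[C@H]2C[C@@H](C1)C2(C)C (prenyl carbons from 3-methylbuta-1,2-diene, CC(C)=C=C)
Why: Brown reverse prenylation, an allylboration in which the prenyl group reacts at its γ-carbon through a chair-like transition state so that quaternary C1 bonds to C2, the d-isopinocampheyl reagent attacking the Si face and setting C2 as the R carbinol (1,3-anti to C4) under reagent control.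

Step 6
Reactants: 11 (4R,6R)-6-(tert-butyldimethylsilyloxy)-9-(4-methoxybenzyloxy)-3,3-dimethylnon-1-en-7-yn-4-ol
Product: 12 (4S,6R)-4-bromo-6-(tert-butyldimethylsilyloxy)-9-(4-methoxybenzyloxy)-3,3-dimethylnon-1-en-7-yne
Conditions: CBr4, P(n-C8H17)3, toluene, 70 °C
Reagents that add atoms: carbon tetrabromide, BrC(Br)(Br)Br
Why: Appel-type bromination under the trioctylphosphine protocol used for hindered secondary alcohols, in which bromide displaces the phosphorus-activated oxygen by SN2 and inverts C2 to S, the flat vinyl group on C1 leaving one flank open to backside attack and the apolar medium disfavouring ionisation.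

Step 7
Reactants: 12 (4S,6R)-4-bromo-6-(tert-butyldimethylsilyloxy)-9-(4-methoxybenzyloxy)-3,3-dimethylnon-1-en-7-yne
Product: 14 (3S,5R)-3-bromo-5-(tert-butyldimethylsilyloxy)-8-(4-methoxybenzyloxy)-2,2-dimethyloct-6-ynal, via vicinal diol 13 (not isolated)
Conditions: OsO4 (2 mol%), NaIO4, 2,6-lutidine, dioxane/H2O, 23 °C
Reagents that add atoms: osmium tetroxide, O=[Os](=O)(=O)=O (delivers the aldehyde oxygen; re-oxidised by sodium periodate, [Na+].[O-][I](=O)(=O)=O)
Why: A second Lemieux–Johnson cleavage turns the vinyl group into the neopentyl C6 aldehyde, which has no α-hydrogen and therefore cannot lose HBr by β-elimination, while alkyne, bromide and ethers are inert.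

Step 8
Reactants: 14 (3S,5R)-3-bromo-5-(tert-butyldimethylsilyloxy)-8-(4-methoxybenzyloxy)-2,2-dimethyloct-6-ynal
Product: 15 (2S,4R,6R)-2-bromo-4-(tert-butyldimethylsilyloxy)-5-[(E)-2-(4-methoxybenzyloxy)ethylidene]-1,1-dimethyl-6-(triethylsilyloxy)cyclohexane (target locants; all three ring substituents cis)
Conditions: Ni(cod)2 (10 mol%), IMes (10 mol%), Et3SiH, THF, 23 °C, slow addition of 14
Reagents that add atoms: triethylsilane, CC[SiH](CC)CC
Why: Zerovalent nickel carrying the carbene ligand binds alkyne and aldehyde and couples them oxidatively to a five-membered nickel–oxygen metallacycle (divalent nickel) in which the C5–C6 bond is made; σ-bond metathesis of the Ni–O bond with Et3SiH then gives the silyl ether and an alkenylnickel hydride, and C–H reductive elimination with retention puts hydrogen on C7 cis to the new bond, so C8 ends cis to C4 (E). The closest known reaction type is the nickel-catalysed reductive cyclisation of alkynals with trialkylsilanes to 2-alkylidenecycloalkanol silyl ethers. The six-membered ring closes in the 6-exo-dig mode. The new C6 stereocentre is under substrate control: in the chair-like transition state C2–Br and C4–OTBS sit equatorial and the aldehyde oxygen, which must lie near the plane of the forming alkene to reach nickel, is pseudo-equatorial as well, which gives the all-cis 2,4,6 pattern. The step needs chemoselectivity for alkyne–aldehyde coupling over activation of the C2–Br bond, and this is secured by the fast intramolecular coupling, the hindered neopentyl-type secondary bromide, the non-enolisable aldehyde and the poor propargylic leaving groups, with slow addition keeping free 14 low.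

Step 9
Reactants: 15 cyclised bis-silyl ether
Product: 17 (2S,4R,6R)-2-bromo-5-[(E)-2-(4-methoxybenzyloxy)ethylidene]-1,1-dimethylcyclohexane-4,6-diol (target locants; cis-diol cis to bromine), via C6 alcohol 16 (not isolated)
Conditions: HF·pyridine, pyridine, THF, 0 to 23 °C
Reagents that add atoms: none
Why: Acidic fluoride desilylation should remove the triethylsilyl ether first and the allylic TBS ether second, a basic fluoride source being avoided because a free C6 alkoxide is aligned through C1 with the equatorial C2–Br bond and could undergo Grob fragmentation.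

Step 10
Reactants: 17 cis-diol
Product: 19 (2S,4S,6S)-2-bromo-4,6-dichloro-5-[(E)-2-(4-methoxybenzyloxy)ethylidene]-1,1-dimethylcyclohexane (target locants), via C4 monochloride 18 (not isolated)
Conditions: PPh3, Cl3CCOCCl3, CH2Cl2, 0 to 23 °C
Reagents that add atoms: hexachloroacetone, ClC(Cl)(Cl)C(=O)C(Cl)(Cl)Cl
Why: Appel-type deoxychlorination with triphenylphosphine and hexachloroacetone, a reagent pair that converts secondary allylic alcohols into chlorides by SN2 with inversion and little allylic transposition, should invert C4 first and C6 second and so place both chlorides cis to each other and trans to bromine.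

Step 11
Reactants: 19 dichloride PMB ether
Product: 20 (E)-2-[(2S,4S,6S)-2-bromo-4,6-dichloro-1,1-dimethylcyclohexan-5-ylidene]ethanol (target locants)
Conditions: DDQ, CH2Cl2/pH 7 buffer, 0 °C
Reagents that add atoms: none
Why: Oxidative cleavage of the 4-methoxybenzyl ether by DDQ (hydride abstraction at the electron-rich benzylic carbon and hydrolysis of the oxocarbenium ion) should free the primary allylic alcohol while allylic chlorides and the alkyl bromide are inert.

Step 12
Reactants: 20 allylic alcohol
Product: 21 target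
Conditions: CBr4, PPh3, CH2Cl2, 0 °C
Reagents that add atoms: carbon tetrabromide, BrC(Br)(Br)Br
Why: Appel bromination by SN2 at the unhindered primary allylic carbon C8, at a temperature where the secondary halides should neither exchange nor rearrange, completes the target with all three stereocentres untouched.

Compound list
1 | 4-methoxybenzyl propargyl ether | C#CCOCc1ccc(OC)cc1 | starting material
2 | lithium acetylide of 1 | [Li]C#CCOCc1ccc(OC)cc1 | intermediate
3 | lithium 1-(dimethylamino)-4-(4-methoxybenzyloxy)but-2-yn-1-olate (hemiaminal alkoxide, racemic) | [Li]OC(N(C)C)C#CCOCc1ccc(OC)cc1 | intermediate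
4 | 4-(4-methoxybenzyloxy)but-2-ynal | O=CC#CCOCc1ccc(OC)cc1 | intermediate
5 | bis(l-isopinocampheyl)borinate ester of 6 | C=CC[C@@H](OB([C@@H]1[C@@H](C)[C@@H]2C[C@H](C1)C2(C)C)[C@@H]1[C@@H](C)[C@@H]2C[C@H](C1)C2(C)C)C#CCOCc1ccc(OC)cc1 | intermediate
6 | (4R)-7-(4-methoxybenzyloxy)hept-1-en-5-yn-4-ol | C=CC[C@@H](O)C#CCOCc1ccc(OC)cc1 | intermediate
7 | (4R)-4-(tert-butyldimethylsilyloxy)-7-(4-methoxybenzyloxy)hept-1-en-5-yne | C=CC[C@@H](O[Si](C)(C)C(C)(C)C)C#CCOCc1ccc(OC)cc1 | intermediate
8 | (4R)-4-(tert-butyldimethylsilyloxy)-7-(4-methoxybenzyloxy)hept-5-yne-1,2-diol (both C2 epimers) | OCC(O)C[C@@H](O[Si](C)(C)C(C)(C)C)C#CCOCc1ccc(OC)cc1 | intermediate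
9 | (3R)-3-(tert-butyldimethylsilyloxy)-6-(4-methoxybenzyloxy)hex-4-ynal | O=CC[C@@H](O[Si](C)(C)C(C)(C)C)C#CCOCc1ccc(OC)cc1 | intermediate
10 | bis(d-isopinocampheyl)borinate ester of 11 | C=CC(C)(C)[C@H](OB([C@H]1[C@H](C)[C@H]2C[C@@H](C1)C2(C)C)[C@H]1[C@H](C)[C@H]2C[C@@H](C1)C2(C)C)C[C@@H](O[Si](C)(C)C(C)(C)C)C#CCOCc1ccc(OC)cc1 | intermediate
11 | (4R,6R)-6-(tert-butyldimethylsilyloxy)-9-(4-methoxybenzyloxy)-3,3-dimethylnon-1-en-7-yn-4-ol | C=CC(C)(C)[C@H](O)C[C@@H](O[Si](C)(C)C(C)(C)C)C#CCOCc1ccc(OC)cc1 | intermediate
12 | (4S,6R)-4-bromo-6-(tert-butyldimethylsilyloxy)-9-(4-methoxybenzyloxy)-3,3-dimethylnon-1-en-7-yne | C=CC(C)(C)[C@@H](Br)C[C@@H](O[Si](C)(C)C(C)(C)C)C#CCOCc1ccc(OC)cc1 | intermediate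
13 | (4S,6R)-4-bromo-6-(tert-butyldimethylsilyloxy)-9-(4-methoxybenzyloxy)-3,3-dimethylnon-7-yne-1,2-diol (both C2 epimers) | OCC(O)C(C)(C)[C@@H](Br)C[C@@H](O[Si](C)(C)C(C)(C)C)C#CCOCc1ccc(OC)cc1 | intermediate
14 | (3S,5R)-3-bromo-5-(tert-butyldimethylsilyloxy)-8-(4-methoxybenzyloxy)-2,2-dimethyloct-6-ynal | O=CC(C)(C)[C@@H](Br)C[C@@H](O[Si](C)(C)C(C)(C)C)C#CCOCc1ccc(OC)cc1 | intermediate
15 | (2S,4R,6R)-2-bromo-4-(tert-butyldimethylsilyloxy)-5-[(E)-2-(4-methoxybenzyloxy)ethylidene]-1,1-dimethyl-6-(triethylsilyloxy)cyclohexane (target locants; Br, OTBS and OTES all cis) | CC1(C)[C@@H](Br)C[C@@H](O[Si](C)(C)C(C)(C)C)/C(=C\COCc2ccc(OC)cc2)[C@H]1O[Si](CC)(CC)CC | intermediate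
16 | (2S,4R,6R)-2-bromo-4-(tert-butyldimethylsilyloxy)-5-[(Z)-2-(4-methoxybenzyloxy)ethylidene]-1,1-dimethylcyclohexan-6-ol (target locants; all cis; C8 cis to C4) | CC1(C)[C@@H](Br)C[C@@H](O[Si](C)(C)C(C)(C)C)/C(=C\COCc2ccc(OC)cc2)[C@H]1O | intermediate
17 | (2S,4R,6R)-2-bromo-5-[(E)-2-(4-methoxybenzyloxy)ethylidene]-1,1-dimethylcyclohexane-4,6-diol (target locants; all cis) | CC1(C)[C@@H](Br)C[C@@H](O)/C(=C\COCc2ccc(OC)cc2)[C@H]1O | intermediate
18 | (2S,4S,6R)-2-bromo-4-chloro-5-[(Z)-2-(4-methoxybenzyloxy)ethylidene]-1,1-dimethylcyclohexan-6-ol (target locants; Cl trans to Br and OH; C8 cis to C4) | CC1(C)[C@@H](Br)C[C@H](Cl)/C(=C\COCc2ccc(OC)cc2)[C@H]1O | intermediate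
19 | (2S,4S,6S)-2-bromo-4,6-dichloro-5-[(E)-2-(4-methoxybenzyloxy)ethylidene]-1,1-dimethylcyclohexane (target locants) | CC1(C)[C@@H](Br)C[C@H](Cl)/C(=C\COCc2ccc(OC)cc2)[C@@H]1Cl | intermediate
20 | (E)-2-[(2S,4S,6S)-2-bromo-4,6-dichloro-1,1-dimethylcyclohexan-5-ylidene]ethanol (target locants) | CC1(C)[C@@H](Br)C[C@H](Cl)/C(=C\CO)[C@@H]1Cl | intermediate
21 | (2S,4S,6S)-2-bromo-5-[(E)-2-bromoethylidene]-4,6-dichloro-1,1-dimethylcyclohexane (target locants) | CC1(C)[C@@H](Br)C[C@H](Cl)/C(=C\CBr)[C@@H]1Cl | target

Total step count: 12. Longest linear sequence: 12 steps (1 to 21).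

Steps most likely to fail, with fallbacks:

The bromination of step 6. Backside displacement at C2 is slowed by the adjacent quaternary carbon, so elimination towards C3, ionisation with 1,2-shift of the vinyl group, or mere persistence of the activated alcohol may win. The fallback leaves the route at aldehyde 9 and returns at aldehyde 14, replacing the vinyl group by an ester that resists ionisation and cannot migrate. A BF3·OEt2-promoted Mukaiyama aldol addition of 1-methoxy-2-methyl-1-(trimethylsilyloxy)prop-1-ene (CH2Cl2, −78 °C), with 1,3-anti induction from the β-silyloxy centre, should give methyl (3R,5R)-5-(tert-butyldimethylsilyloxy)-3-hydroxy-8-(4-methoxybenzyloxy)-2,2-dimethyloct-6-ynoate F1. Triflation (Tf2O, pyridine, CH2Cl2, −20 °C) should give methyl (3R,5R)-5-(tert-butyldimethylsilyloxy)-8-(4-methoxybenzyloxy)-2,2-dimethyl-3-(trifluoromethylsulfonyloxy)oct-6-ynoate F2. Bu4NBr (toluene, 0 to 23 °C) should displace the triflate with inversion to methyl (3S,5R)-3-bromo-5-(tert-butyldimethylsilyloxy)-8-(4-methoxybenzyloxy)-2,2-dimethyloct-6-ynoate F3. Reduction of the hindered ester with i-Bu2AlH (CH2Cl2, −78 °C) then gives 14.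

The cyclisation of step 8. Low-valent nickel may abstract bromine from C2 or insert into the C2–Br bond, the silane may reduce aldehyde or alkyne before ring closure, and facial control at C6 may fall short. The fallback leaves at 14 and returns at 16. It replaces silane-terminated nickel catalysis by the hydrogen-mediated reductive cyclisation of acetylenic aldehydes under a cationic monovalent rhodium catalyst ([Rh(cod)2]OTf, a BIPHEP-type bisphosphine, a carboxylic acid co-catalyst, H2 at 1 atm, 1,2-dichloroethane, 25 to 40 °C). Oxidative coupling at rhodium followed by hydrogenolysis should give the free C6 alcohol 16 directly, with the same syn delivery of hydrogen to C7; alkyl bromides are inert to this catalyst and a chiral bisphosphine can reinforce the C6 configuration. Compound 16 is then isolated and carried through step 9, where only the TBS ether remains to be cleaved. New compounds: none F0.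

The double chlorination of step 10. Substitution at the neopentyl, allylic C6 centre may lag behind that at C4 and then, with the new C4 chloride syn-axial to the incoming nucleophile, divert to allylic transposition (chloride entering at C7) or to ionisation with loss of configuration; the cis-1,3-diol may also tie up phosphorus as a cyclic phosphorane. The fallback leaves at 15 and returns at 19, treating the carbinols one at a time, hindered centre first. PPTS in MeOH (0 °C) should remove only the triethylsilyl ether and give 16, now isolated. 1-Chloro-N,N,2-trimethylprop-1-en-1-amine (Ghosez reagent, CH2Cl2, 0 to 23 °C) should chlorinate C6 with inversion under neutral conditions, while only hydrogens are syn-axial to the entering chloride, giving (2S,4R,6S)-2-bromo-4-(tert-butyldimethylsilyloxy)-6-chloro-5-[(E)-2-(4-methoxybenzyloxy)ethylidene]-1,1-dimethylcyclohexane F4. HF·pyridine (THF, 0 to 23 °C) should free (2S,4R,6S)-2-bromo-6-chloro-5-[(E)-2-(4-methoxybenzyloxy)ethylidene]-1,1-dimethylcyclohexan-4-ol F5. A single triphenylphosphine–hexachloroacetone chlorination at the less hindered C4 then gives 19.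

Further compounds
F1 | step 6 | methyl (3R,5R)-5-(tert-butyldimethylsilyloxy)-3-hydroxy-8-(4-methoxybenzyloxy)-2,2-dimethyloct-6-ynoate | COC(=O)C(C)(C)[C@H](O)C[C@@H](O[Si](C)(C)C(C)(C)C)C#CCOCc1ccc(OC)cc1
F2 | step 6 | methyl (3R,5R)-5-(tert-butyldimethylsilyloxy)-8-(4-methoxybenzyloxy)-2,2-dimethyl-3-(trifluoromethylsulfonyloxy)oct-6-ynoate | COC(=O)C(C)(C)[C@H](OS(=O)(=O)C(F)(F)F)C[C@@H](O[Si](C)(C)C(C)(C)C)C#CCOCc1ccc(OC)cc1
F3 | step 6 | methyl (3S,5R)-3-bromo-5-(tert-butyldimethylsilyloxy)-8-(4-methoxybenzyloxy)-2,2-dimethyloct-6-ynoate | COC(=O)C(C)(C)[C@@H](Br)C[C@@H](O[Si](C)(C)C(C)(C)C)C#CCOCc1ccc(OC)cc1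
F0 | step 8 | none | none
F4 | step 10 | (2S,4R,6S)-2-bromo-4-(tert-butyldimethylsilyloxy)-6-chloro-5-[(E)-2-(4-methoxybenzyloxy)ethylidene]-1,1-dimethylcyclohexane (target locants) | CC1(C)[C@@H](Br)C[C@@H](O[Si](C)(C)C(C)(C)C)/C(=C\COCc2ccc(OC)cc2)[C@@H]1Cl
F5 | step 10 | (2S,4R,6S)-2-bromo-6-chloro-5-[(E)-2-(4-methoxybenzyloxy)ethylidene]-1,1-dimethylcyclohexan-4-ol (target locants) | CC1(C)[C@@H](Br)C[C@@H](O)/C(=C\COCc2ccc(OC)cc2)[C@@H]1Cl
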